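Compound numbers used throughout are those of the steps and the compound list below (1–19; the target is 19).

## The problem

The target 19 is two coumarins joined by one oxygen, from C6 of unit A (a 7-hydroxycoumarin) to C5' of unit B (a 6',7'-dihydroxycoumarin). It has no stereocentre, so the whole difficulty is connectivity and regiochemistry. The bridging oxygen sits on C5', between the peri carbon C4a' and the oxygen on C6', on a benzene ring whose only free position is C8'. Arylating so hindered and electron-rich an oxygen is the weakest way to make the ether. Unit B carries two oxygens flanking C4a' (O1' and the C5' oxygen) that differ only in their far neighbours (C8'–H against C6'–O). The synthesis must tell them apart so that one closes the lactone and the other becomes the bridge. Both lactones are Michael acceptors that open with hydroxide or alkoxide, and the catechol and phenols oxidise easily, so the three hydroxyl groups are carried as methyl ethers to the last step. The benzene ring of unit A has oxygen on C6, C7 and C8a, carbon on C4a and hydrogen on C5 and C8. This maps onto a 1,3-dioxygenated diene C8a–C8–C7–C6 with the aryloxy group on its C6 terminus, plus an acetylenic aldehyde supplying C4a, C5 and C4 (the formyl carbon). That mapping is what makes the key step possible.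

## Retrosynthesis

**19 from 18.** The three O–CH3 bonds are cut last. Methyl ethers are preferred to benzyl ethers because hydrogenolysis could saturate the C3–C4 bonds, whereas BBr3 leaves lactones and the diaryl ether alone. The tri-O-methyl ether 18 has the same skeleton but none of the oxidisable phenols. The forward step must cleave three ethers completely, one of them hindered (C6').

**18 from 15.** The pyranone of unit A is opened at C3=C4 and O1–C2, giving salicylaldehyde 15. An ortho-hydroxy aldehyde fixes both ends of the new ring, whereas a Pechmann-type closure onto a phenol would leave a regiochemical choice. The forward step is an olefination with a two-carbon ylide under conditions that let the (Z)-ester form and lactonise.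

**15 from 10 and 12 (key disconnection).** The benzene ring of unit A is taken apart at C5–C6 and C4a–C8a, giving diene 10 and prop-2-ynal 12. The neighbouring cut, at the C6–O bond, would require arylation of the hindered C5' oxygen. Here that oxygen is instead bonded to an sp3 carbon early and the arene is grown around it. Diene 10 is acyclic in the part that becomes ring A. The forward reaction needs three things:
- regiochemistry, with the aryloxy terminus bonding to the alkyne terminus;
- chemoselectivity for the alkyne over the formyl C=O;
- aromatisation by loss of methanol and not of the aryloxy group.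

**12 from 11.** Prop-2-ynal polymerises on storage, so it is made by oxidising propargyl alcohol 11 immediately before use.

**10 from 9.** The diene is the silyl dienol ether of ester 9 (cut at O–Si, with removal of the γ hydrogen). Ester 9 is stable and storable. The forward step must deprotonate the γ-CH2 without touching the lactone of unit B.

**9 from 7 (through 8), and 7 from 6.** The pyranone of unit B is cut at O1'–C2' and C3'=C4'. The lactonising oxygen is marked in advance as a pivalate, so closure does not depend on a 2,6-dihydroxybenzaldehyde choosing between its two hydroxyl groups. A Z-selective olefination at low temperature is chosen over the thermal Wittig reaction above 200 °C. The side chain of 6 is an allyl aryl ether with a free para position, and it could undergo Claisen rearrangement at that temperature. The forward step needs Z-selectivity at a di-ortho-substituted aldehyde.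

**6 from 4 and 5.** The O–CH2 bond is cut between the future bridge oxygen and the carbon that becomes C6. Substitution at a primary allylic bromide is little affected by the two ortho substituents that would cripple an arylation. Bromide 5 already is the methyl enol ether, which saves a separate enol etherification. It also avoids placing an α-aryloxy ketone next to a formyl group, where aldol closure to a benzofuran would threaten.

**4 from 3, 3 from 2, 2 from 1.** The cuts are the O–CH3 bond ortho to the formyl group, the O–acyl bond, and the C–CHO bond. Chelation to the formyl oxygen singles out the one ortho methoxy group of 3 for cleavage, while the pivalate covers the other ortho oxygen. Phenol 1 is symmetrical, so formylation has one outcome.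

## Roads not taken

**Alternative 1:** The cut is at both lactone aryl C–O bonds (O1–C8a and O1'–C8a'), leading back to the bis-(E)-cinnamic acid A2. In the forward step, blue light with (−)-riboflavin and O2 would isomerise each acrylic acid and close each carboxylate oxidatively onto its ortho C–H. The product A1 is the same compound as 18.
- Merits: two rings form in one operation. No oxygen has to be placed on C8a or C8a' beforehand, so the problem of telling the two flanking oxygens of unit B apart disappears. A1 could be reached in about half the steps needed for 18, with no silyl diene and no prop-2-ynal.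
- Weak points: the arene of unit A in A2 has two open ortho positions (C8a and C5), so regiochemistry rests on substrate bias, not on construction. The oxidative event must succeed twice on one electron-rich diaryl ether that can over-oxidise. The ether of A2 still comes from an arylation next to two ortho substituents, workable only with an activated aryl halide.
- Comparison: this road is clearly shorter. The chosen plan sets against it that every ring position is fixed by the substrate, that no oxidation is run on the polyoxygenated arenes, and that the hindered ether bond is made by alkylation.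

**Alternative 2:** The cut is at C4a'–C8a' and C5'–C6' of the benzene ring of unit B. In the forward step, the aryl ynol ether A4 is heated with cyclobutenone A5 (Danheiser benzannulation). A vinylketene forms, adds to the ynol ether, and the resulting cyclobutenone opens and closes to phenol A3 with all six substituents of ring B in place.
- Merits: the pentasubstituted ring, the hardest part of the target, is assembled in one thermal cascade with regiochemistry dictated by mechanism. The chosen plan spends steps 1–3 on the same problem.
- Weak points: A5 is a multi-step building block. A4 needs an acetylide step with an alkyllithium, which a coumarin lactone does not tolerate, so the pyranone of unit A would have to be built afterwards or carried masked. A3 still needs desilylation, oxidation, olefination–lactonisation and demethylation.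
- Comparison: this road is better in how directly it sets the substitution of ring B. The chosen plan sets against it catalogue building blocks (1, 5, 11) and a key step run without organolithium reagents.

**Alternative 3:** The cut is at C5–C6 and C8–C8a of ring A at the cyclohexanedione oxidation level. In the forward step, aryloxyacetone A7 and methyl acrylate A8 combine under KOtBu by Michael addition and Claisen condensation to give dione A6.
- Merits: the reagents are cheap and robust, with no moisture-sensitive diene and no hazardous ynal. The C7 oxygen arrives free, so one ether fewer has to be cleaved at the end.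
- Weak points: A6 must be dehydrogenated to the benzene-1,3-diol A9, and C4a must then be functionalised before the pyranone can close. In A6 the aryloxy group sits on an sp3 carbon next to a ketone, so loss of aryloxide would aromatise the ring without any oxidant and sever the two halves. The annulation also exposes the lactone of unit B to stoichiometric alkoxide under equilibrating conditions, and A7 has two enolisable positions.
- Comparison: this road is at least as good in cost and scalability. The chosen plan sets against it that ring A arrives directly at the arene oxidation level with the formyl handle on C4a, and that its intermediate cannot aromatise by losing the aryloxy group. The chosen plan does share a base-sensitivity problem, in step 7, but under kinetic conditions at −78 °C.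

Key step: step 9

Remark on the chemistry: 1, 5 and 11 are taken as catalogue compounds; the ketene acetal geometry written for 10 is the one expected from γ-deprotonation through the ester-bound lithium amide and does not reach the product.

## Route

Step 1
Reactants: 1 3,4,5-trimethoxyphenol
Product: 2 6-hydroxy-2,3,4-trimethoxybenzaldehyde
Conditions: MgCl2, Et3N, (CH2O)n, MeCN, reflux; then 1 M HCl
Reagents that add atoms: formaldehyde (as paraformaldehyde), C=O
Why: Magnesium-phenoxide-directed ortho-formylation (Casnati–Skattebøl type): formaldehyde adds ortho to the chelated phenoxide and a second equivalent oxidises the benzylic alkoxide by hydride transfer. The two ortho positions of 1 are equivalent, so one aldehyde results.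

Step 2
Reactants: 2 6-hydroxy-2,3,4-trimethoxybenzaldehyde
Product: 3 2-formyl-3,4,5-trimethoxyphenyl 2,2-dimethylpropanoate
Conditions: PivCl, Et3N, DMAP (cat.), CH2Cl2, 0 °C to rt
Reagents that add atoms: pivaloyl chloride, CC(C)(C)C(Cl)=O
Why: DMAP-catalysed O-acylation of a phenol. The hindered pivalate marks the oxygen that will become O1' and should tolerate BCl3 and carbonate.

Step 3
Reactants: 3 2-formyl-3,4,5-trimethoxyphenyl 2,2-dimethylpropanoate
Product: 4 2-formyl-3-hydroxy-4,5-dimethoxyphenyl 2,2-dimethylpropanoate
Conditions: BCl3 (1.2 equiv), CH2Cl2, −78 to 0 °C; then H2O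
Reagents that add atoms: none
Why: Chelation-controlled ether cleavage: BCl3 binds the formyl oxygen and the only methoxy group ortho to it in a six-membered chelate, and chloride removes that methyl group. The same selectivity is standard for 2,3,4-trimethoxybenzaldehydes, and aryl esters are not cleaved under these conditions.

Step 4
Reactants: 4 2-formyl-3-hydroxy-4,5-dimethoxyphenyl 2,2-dimethylpropanoate; 5 methyl (2E)-4-bromo-3-methoxybut-2-enoate
Product: 6 methyl (2E)-4-[3-(2,2-dimethylpropanoyloxy)-2-formyl-5,6-dimethoxyphenoxy]-3-methoxybut-2-enoate
Conditions: K2CO3, DMF, rt to 40 °C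
Reagents that add atoms: none
Why: Williamson ether synthesis of a phenoxide with a primary allylic bromide. 4-Halo-3-methoxybut-2-enoates are established O-alkylating agents for phenols, and the (E)-enol ether geometry is carried over untouched.

Step 5
Reactants: 6 methyl (2E)-4-[3-(2,2-dimethylpropanoyloxy)-2-formyl-5,6-dimethoxyphenoxy]-3-methoxybut-2-enoate
Product: 7 methyl (2E)-4-{3-(2,2-dimethylpropanoyloxy)-5,6-dimethoxy-2-[(1Z)-3-methoxy-3-oxoprop-1-en-1-yl]phenoxy}-3-methoxybut-2-enoate
Conditions: (CF3CH2O)2P(O)CH2CO2Me, KN(SiMe3)2, 18-crown-6, THF, −78 °C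
Reagents that add atoms: methyl 2-[bis(2,2,2-trifluoroethoxy)phosphoryl]acetate, COC(=O)CP(=O)(OCC(F)(F)F)OCC(F)(F)F
Why: Still–Gennari variant of the Horner–Wadsworth–Emmons olefination. The bis(trifluoroethyl) phosphonate under dissociating conditions gives (Z)-cinnamates from aryl aldehydes by kinetic control, which is the geometry the lactone needs; the stabilised anion is too weak a base to touch the γ-CH2 of the side chain.

Step 6
Reactants: 7 methyl (2E)-4-{3-(2,2-dimethylpropanoyloxy)-5,6-dimethoxy-2-[(1Z)-3-methoxy-3-oxoprop-1-en-1-yl]phenoxy}-3-methoxybut-2-enoate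
Product: 9 methyl (2E)-4-[(6,7-dimethoxy-2-oxo-2H-chromen-5-yl)oxy]-3-methoxybut-2-enoate, via phenol (Z)-cinnamate 8 (not isolated)
Conditions: K2CO3 (0.2 equiv), MeOH, rt; then AcOH
Reagents that add atoms: none
Why: Base-catalysed transesterification removes the aryl pivalate, and the freed phenoxide, held next to the (Z)-ester, closes the six-membered lactone by intramolecular acyl substitution. Because both remaining esters are methyl esters, methoxide exchange elsewhere is degenerate.

Step 7
Reactants: 9 methyl (2E)-4-[(6,7-dimethoxy-2-oxo-2H-chromen-5-yl)oxy]-3-methoxybut-2-enoate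
Product: 10 5-{[(1Z,3Z)-2,4-dimethoxy-4-(trimethylsilyloxy)buta-1,3-dien-1-yl]oxy}-6,7-dimethoxy-2H-chromen-2-one
Conditions: LiN(iPr)2 (LDA, commercial solution) added to 9 and Me3SiCl, THF, −78 °C; hexane trituration and filtration under argon, used crude
Reagents that add atoms: chlorotrimethylsilane, C[Si](C)(C)Cl
Why: Kinetic γ-deprotonation of a 3-methoxybut-2-enoate and O-silylation of the extended enolate, the standard preparation of 1,3-dimethoxy-1-silyloxybutadienes. The aryloxy group acidifies the γ-CH2, the hindered amide should not add to the lactone at −78 °C, and trapping in situ keeps the dienolate short-lived. The aryloxy group is expected on the outer side of the diene, away from the ester-derived terminus.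

Step 8
Reactants: 11 prop-2-yn-1-ol
Product: 12 prop-2-ynal
Conditions: CrO3, H2SO4, H2O, 2–10 °C, 40–60 mmHg, distilled into a −78 °C trap; dried (MgSO4), taken up in toluene, used at once
Reagents that add atoms: none
Why: Chromic acid oxidation of a primary propargylic alcohol with removal of the volatile aldehyde from the oxidant as it forms, the standard preparation of prop-2-ynal.

Step 9
Reactants: 10 5-{[(1Z,3Z)-2,4-dimethoxy-4-(trimethylsilyloxy)buta-1,3-dien-1-yl]oxy}-6,7-dimethoxy-2H-chromen-2-one; 12 prop-2-ynal
Product: 15 5-[(6,7-dimethoxy-2-oxo-2H-chromen-5-yl)oxy]-2-hydroxy-4-methoxybenzaldehyde, via cyclohexa-1,4-diene cycloadduct 13 (not isolated), via aryl trimethylsilyl ether 14 (not isolated)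
Conditions: 12 (1.5 equiv), toluene, −20 °C to rt, then 50 °C; then 0.5 M HCl, THF, 0 °C
Reagents that add atoms: none
Why: A normal-electron-demand Diels–Alder reaction, concerted but strongly asynchronous: the aryloxy-bearing diene terminus, to which all three donor oxygens push electron density, bonds to the β-carbon of the ynal (C5–C6), and the ketene acetal carbon bonds to the formyl-bearing carbon (C4a–C8a). The closest known reaction type is the Diels–Alder aromatisation of 1,3-dialkoxy-1-silyloxybutadienes with acetylenic esters, ketones and aldehydes to give salicylate-type arenes. The benzene ring of unit A is closed by this (4+2) cycloaddition, both σ bonds in one step, as cyclohexa-1,4-diene 13. The two sp3 centres of 13 (the ketal carbon C8a and C6) are erased on aromatisation, so no stereocentre has to be controlled. Methoxide ionises from the ketal carbon to a cation stabilised by the silyloxy group and the C7 methoxy group, and loss of the C6 proton gives silyl ether 14, which the acidic work-up hydrolyses to phenol 15. The aryloxy group stays: C8a has no hydrogen for an elimination, and its ionisation would put no charge on an oxygen-bearing carbon and one on the formyl-bearing carbon. The step needs regioselectivity, secured by the matched polarisation of diene and ynal, which places the formyl group ortho to the new phenol. It also needs chemoselectivity for the alkyne over the formyl C=O, secured by omitting any Lewis acid so that carbonyl addition stays slow.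

Step 10
Reactants: 15 5-[(6,7-dimethoxy-2-oxo-2H-chromen-5-yl)oxy]-2-hydroxy-4-methoxybenzaldehyde
Product: 18 5-[(7-methoxy-2-oxo-2H-chromen-6-yl)oxy]-6,7-dimethoxy-2H-chromen-2-one, via ethyl (E)-2-hydroxycinnamate 16 (not isolated), via ethyl (Z)-2-hydroxycinnamate 17 (not isolated)
Conditions: Ph3P=CHCO2Et, PhNEt2, reflux
Reagents that add atoms: ethyl (triphenylphosphoranylidene)acetate, CCOC(=O)C=P(c1ccccc1)(c1ccccc1)c1ccccc1
Why: Wittig olefination of a salicylaldehyde with a stabilised ylide, the classical one-pot coumarin synthesis. At the reflux temperature of N,N-diethylaniline the (E)-cinnamate equilibrates with the (Z)-isomer, which lactonises irreversibly with loss of ethanol; no allyl ether remains at this stage.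

Step 11
Reactants: 18 5-[(7-methoxy-2-oxo-2H-chromen-6-yl)oxy]-6,7-dimethoxy-2H-chromen-2-one
Product: 19 6,7-dihydroxy-5-[(7-hydroxy-2-oxo-2H-chromen-6-yl)oxy]-2H-chromen-2-one
Conditions: BBr3 (excess), CH2Cl2, −78 °C to rt; then ice water, under argon
Reagents that add atoms: none
Why: Lewis-acid ether cleavage: BBr3 coordinates each methoxy oxygen and bromide removes the methyl group by SN2. Coumarin lactones and diaryl ethers are inert to these conditions, and hydrolysis of the aryl borates frees the three phenols.

## Compound list

1 | 3,4,5-trimethoxyphenol | COc1cc(O)cc(OC)c1OC | starting material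
2 | 6-hydroxy-2,3,4-trimethoxybenzaldehyde | COc1cc(O)c(C=O)c(OC)c1OC | intermediate
3 | 2-formyl-3,4,5-trimethoxyphenyl 2,2-dimethylpropanoate | CC(C)(C)C(=O)Oc1cc(OC)c(OC)c(OC)c1C=O | intermediate
4 | 2-formyl-3-hydroxy-4,5-dimethoxyphenyl 2,2-dimethylpropanoate | CC(C)(C)C(=O)Oc1cc(OC)c(OC)c(O)c1C=O | intermediate
5 | methyl (2E)-4-bromo-3-methoxybut-2-enoate | COC(=O)/C=C(/OC)CBr | starting material
6 | methyl (2E)-4-[3-(2,2-dimethylpropanoyloxy)-2-formyl-5,6-dimethoxyphenoxy]-3-methoxybut-2-enoate | COC(=O)/C=C(/OC)COc1c(OC)c(OC)cc(OC(=O)C(C)(C)C)c1C=O | intermediate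
7 | methyl (2E)-4-{3-(2,2-dimethylpropanoyloxy)-5,6-dimethoxy-2-[(1Z)-3-methoxy-3-oxoprop-1-en-1-yl]phenoxy}-3-methoxybut-2-enoate | COC(=O)/C=C(/OC)COc1c(OC)c(OC)cc(OC(=O)C(C)(C)C)c1/C=C\C(=O)OC | intermediate
8 | methyl (2E)-4-{3-hydroxy-5,6-dimethoxy-2-[(1Z)-3-methoxy-3-oxoprop-1-en-1-yl]phenoxy}-3-methoxybut-2-enoate | COC(=O)/C=C(/OC)COc1c(OC)c(OC)cc(O)c1/C=C\C(=O)OC | intermediate
9 | methyl (2E)-4-[(6,7-dimethoxy-2-oxo-2H-chromen-5-yl)oxy]-3-methoxybut-2-enoate | COC(=O)/C=C(/OC)COc1c(OC)c(OC)cc2oc(=O)ccc12 | intermediate
10 | 5-{[(1Z,3Z)-2,4-dimethoxy-4-(trimethylsilyloxy)buta-1,3-dien-1-yl]oxy}-6,7-dimethoxy-2H-chromen-2-one | CO/C(O[Si](C)(C)C)=C/C(OC)=C/Oc1c(OC)c(OC)cc2oc(=O)ccc12 | intermediate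
11 | prop-2-yn-1-ol | C#CCO | starting material
12 | prop-2-ynal | C#CC=O | intermediate
13 | rac-3-[(6,7-dimethoxy-2-oxo-2H-chromen-5-yl)oxy]-4,6-dimethoxy-6-(trimethylsilyloxy)cyclohexa-1,4-diene-1-carbaldehyde, 6-methoxy group cis to the 3-aryloxy group (racemic, one enantiomer drawn) | O=CC1=C[C@H](Oc2c(OC)c(OC)cc3oc(=O)ccc23)C(OC)=C[C@@]1(OC)O[Si](C)(C)C | intermediate
14 | 5-[(6,7-dimethoxy-2-oxo-2H-chromen-5-yl)oxy]-4-methoxy-2-(trimethylsilyloxy)benzaldehyde | O=Cc1cc(Oc2c(OC)c(OC)cc3oc(=O)ccc23)c(OC)cc1O[Si](C)(C)C | intermediate
15 | 5-[(6,7-dimethoxy-2-oxo-2H-chromen-5-yl)oxy]-2-hydroxy-4-methoxybenzaldehyde | O=Cc1cc(Oc2c(OC)c(OC)cc3oc(=O)ccc23)c(OC)cc1O | intermediate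
16 | ethyl (2E)-3-{5-[(6,7-dimethoxy-2-oxo-2H-chromen-5-yl)oxy]-2-hydroxy-4-methoxyphenyl}prop-2-enoate | CCOC(=O)/C=C/c1cc(Oc2c(OC)c(OC)cc3oc(=O)ccc23)c(OC)cc1O | intermediate
17 | ethyl (2Z)-3-{5-[(6,7-dimethoxy-2-oxo-2H-chromen-5-yl)oxy]-2-hydroxy-4-methoxyphenyl}prop-2-enoate | CCOC(=O)/C=C\c1cc(Oc2c(OC)c(OC)cc3oc(=O)ccc23)c(OC)cc1O | intermediate
18 | 5-[(7-methoxy-2-oxo-2H-chromen-6-yl)oxy]-6,7-dimethoxy-2H-chromen-2-one | COc1cc2oc(=O)ccc2cc1Oc1c(OC)c(OC)cc2oc(=O)ccc12 | intermediate
19 | 6,7-dihydroxy-5-[(7-hydroxy-2-oxo-2H-chromen-6-yl)oxy]-2H-chromen-2-one | O=c1ccc2cc(Oc3c(O)c(O)cc4oc(=O)ccc34)c(O)cc2o1 | target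

Total step count: 11. Longest linear sequence: 10 steps (steps 1–7 and 9–11); step 8 is a one-step side branch.

## Least certain steps

**Step 9 (key step).** The diene may add to the formyl C=O of the ynal (vinylogous aldol or hetero-Diels–Alder pathway) instead of across the alkyne, because the ynal is a strong carbonyl electrophile and the diene a strong nucleophile. Protodesilylation of the diene by traces of acid and polymerisation of the ynal would also lower conversion. The fallback, which sets out from 10 and comes back at 15, replaces the formyl group by an amide that cannot take part in carbonyl addition. Diene 10 is heated in toluene with the Weinreb amide of propiolic acid (N-methoxy-N-methylprop-2-ynamide, C#CC(=O)N(C)OC), and the same loss of methanol and silyl ether hydrolysis should give 5-[(6,7-dimethoxy-2-oxo-2H-chromen-5-yl)oxy]-2-hydroxy-N,4-dimethoxy-N-methylbenzamide F1. Reduction of F1 with Cp2Zr(H)Cl in THF at rt, a reagent that takes tertiary amides to aldehydes and spares esters and lactones, should then deliver 15.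

**Step 7.** The dienolate may attack the lactone of unit B before it is silylated. The likeliest mode is conjugate addition of its γ-carbon to C4', which lies peri to the side chain; addition of the amide base itself is a lesser risk. Deprotonation with the aryloxy group turned inward would give a diene that cannot cycloadd. The fallback, which sets out from 6 and comes back at 18, carries unit B as a masked salicylaldehyde through diene formation and cycloaddition:
- Aldehyde 6 is acetalised (HC(OMe)3, TsOH cat., MeOH) to methyl (2E)-4-[2-(dimethoxymethyl)-3-(2,2-dimethylpropanoyloxy)-5,6-dimethoxyphenoxy]-3-methoxybut-2-enoate F2.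
- LiN(iPr)2 and Me3SiCl at −78 °C give the diene 2-(dimethoxymethyl)-3-{[(1Z,3Z)-2,4-dimethoxy-4-(trimethylsilyloxy)buta-1,3-dien-1-yl]oxy}-4,5-dimethoxyphenyl 2,2-dimethylpropanoate F3.
- Cycloaddition with 12 and acidic work-up, which also hydrolyses the acetal, give 2-formyl-3-(5-formyl-4-hydroxy-2-methoxyphenoxy)-4,5-dimethoxyphenyl 2,2-dimethylpropanoate F4.
- K2CO3 in MeOH frees 2-(5-formyl-4-hydroxy-2-methoxyphenoxy)-6-hydroxy-3,4-dimethoxybenzaldehyde F5.
- A double Wittig olefination–lactonisation (Ph3P=CHCO2Et, PhNEt2, reflux) closes both pyranones and gives 18. The regiochemistry of unit B is fixed because only one hydroxyl flanks its formyl group.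

**Step 5.** Addition to the di-ortho-substituted, electron-rich aldehyde may be slow, and Z-selectivity may erode, leaving (E)-ester that cannot lactonise in step 6. The fallback, which sets out from 6 and comes back at 9, uses a ring-closing olefination whose geometry is forced by the ring:
- Methanolysis of 6 (K2CO3, MeOH) gives methyl (2E)-4-(2-formyl-3-hydroxy-5,6-dimethoxyphenoxy)-3-methoxybut-2-enoate F6.
- Acylation with ClCH2COCl and pyridine gives methyl (2E)-4-[3-(2-chloroacetoxy)-2-formyl-5,6-dimethoxyphenoxy]-3-methoxybut-2-enoate F7.
- PPh3 converts F7 into {2-[2-formyl-3-{[(2E)-2,4-dimethoxy-4-oxobut-2-en-1-yl]oxy}-4,5-dimethoxyphenoxy]-2-oxoethyl}triphenylphosphonium chloride F8.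
- Et3N generates the ylide, which closes the pyranone by intramolecular Wittig reaction to 9.

**Step 3.** Over-reaction is the risk: a second demethylation at the neighbouring methoxy group through the boron phenoxide, or partial loss of the pivalate. The fallback, which sets out from 2 and comes back at 4, reverses the order and differentiates by sterics. BCl3 on 2 gives 2,6-dihydroxy-3,4-dimethoxybenzaldehyde F9. One equivalent of PivCl with Et3N at −20 °C should then acylate the less hindered hydroxyl, the one flanked by hydrogen, and give 4.

## Further compounds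

F1 | step 9 | 5-[(6,7-dimethoxy-2-oxo-2H-chromen-5-yl)oxy]-2-hydroxy-N,4-dimethoxy-N-methylbenzamide | CON(C)C(=O)c1cc(Oc2c(OC)c(OC)cc3oc(=O)ccc23)c(OC)cc1O
F2 | step 7 | methyl (2E)-4-[2-(dimethoxymethyl)-3-(2,2-dimethylpropanoyloxy)-5,6-dimethoxyphenoxy]-3-methoxybut-2-enoate | COC(=O)/C=C(/OC)COc1c(OC)c(OC)cc(OC(=O)C(C)(C)C)c1C(OC)OC
F3 | step 7 | 2-(dimethoxymethyl)-3-{[(1Z,3Z)-2,4-dimethoxy-4-(trimethylsilyloxy)buta-1,3-dien-1-yl]oxy}-4,5-dimethoxyphenyl 2,2-dimethylpropanoate | CO/C(O[Si](C)(C)C)=C/C(OC)=C/Oc1c(OC)c(OC)cc(OC(=O)C(C)(C)C)c1C(OC)OC
F4 | step 7 | 2-formyl-3-(5-formyl-4-hydroxy-2-methoxyphenoxy)-4,5-dimethoxyphenyl 2,2-dimethylpropanoate | O=Cc1cc(Oc2c(OC)c(OC)cc(OC(=O)C(C)(C)C)c2C=O)c(OC)cc1O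
F5 | step 7 | 2-(5-formyl-4-hydroxy-2-methoxyphenoxy)-6-hydroxy-3,4-dimethoxybenzaldehyde | O=Cc1cc(Oc2c(OC)c(OC)cc(O)c2C=O)c(OC)cc1O
F6 | step 5 | methyl (2E)-4-(2-formyl-3-hydroxy-5,6-dimethoxyphenoxy)-3-methoxybut-2-enoate | COC(=O)/C=C(/OC)COc1c(OC)c(OC)cc(O)c1C=O
F7 | step 5 | methyl (2E)-4-[3-(2-chloroacetoxy)-2-formyl-5,6-dimethoxyphenoxy]-3-methoxybut-2-enoate | COC(=O)/C=C(/OC)COc1c(OC)c(OC)cc(OC(=O)CCl)c1C=O
F8 | step 5 | {2-[2-formyl-3-{[(2E)-2,4-dimethoxy-4-oxobut-2-en-1-yl]oxy}-4,5-dimethoxyphenoxy]-2-oxoethyl}triphenylphosphonium chloride | COC(=O)/C=C(/OC)COc1c(OC)c(OC)cc(OC(=O)C[P+](c2ccccc2)(c2ccccc2)c2ccccc2)c1C=O.[Cl-]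
F9 | step 3 | 2,6-dihydroxy-3,4-dimethoxybenzaldehyde | COc1cc(O)c(C=O)c(O)c1OC
A1 | alternative 1 | 5-[(7-methoxy-2-oxo-2H-chromen-6-yl)oxy]-6,7-dimethoxy-2H-chromen-2-one (identical with 18) | COc1cc2oc(=O)ccc2cc1Oc1c(OC)c(OC)cc2oc(=O)ccc12
A2 | alternative 1 | (2E)-3-{3-[6-((E)-2-carboxyethenyl)-2,3-dimethoxyphenoxy]-4-methoxyphenyl}prop-2-enoic acid | COc1ccc(/C=C/C(O)=O)cc1Oc1c(OC)c(OC)ccc1/C=C/C(O)=O
A3 | alternative 2 | 6-[2-(tert-butyldimethylsilyloxymethyl)-3-hydroxy-5,6-dimethoxyphenoxy]-7-methoxy-2H-chromen-2-one | COc1cc2oc(=O)ccc2cc1Oc1c(OC)c(OC)cc(O)c1CO[Si](C)(C)C(C)(C)C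
A4 | alternative 2 | 6-{[3-(tert-butyldimethylsilyloxy)prop-1-yn-1-yl]oxy}-7-methoxy-2H-chromen-2-one | COc1cc2oc(=O)ccc2cc1OC#CCO[Si](C)(C)C(C)(C)C
A5 | alternative 2 | 2,3-dimethoxycyclobut-2-en-1-one | COC1=C(OC)C(=O)C1
A6 | alternative 3 | 4-[(6,7-dimethoxy-2-oxo-2H-chromen-5-yl)oxy]cyclohexane-1,3-dione (racemic) | O=C1CC(=O)C(Oc2c(OC)c(OC)cc3oc(=O)ccc23)CC1
A7 | alternative 3 | 6,7-dimethoxy-5-(2-oxopropoxy)-2H-chromen-2-one | CC(=O)COc1c(OC)c(OC)cc2oc(=O)ccc12
A8 | alternative 3 | methyl prop-2-enoate | COC(=O)C=C
A9 | alternative 3 | 5-(2,4-dihydroxyphenoxy)-6,7-dimethoxy-2H-chromen-2-one | Oc1ccc(Oc2c(OC)c(OC)cc3oc(=O)ccc23)c(O)c1
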